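**Assumption:** the SMILES has no stereocentre, so the target is achiral and "single enantiomer" means the constitution as drawn; substrates, intermediates and the target are numbered, reagents are given by name and SMILES.

**Retrosynthetic overview**
- The target is 1,7-bis(4-hydroxy-3-methoxyphenyl)heptan-3-one; the obvious C4–C5 aldol (zingerone plus an arylpropanal or coniferaldehyde, then H2) is deliberately set aside.
- Key disconnection C5–C6: a photoredox decarboxylative radical conjugate (Giese) addition of a 2-arylethyl radical to an aryl-ethyl vinyl ketone.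
- Both partners come from one commercial acid, dihydroferulic acid (1): the vinyl ketone via its Weinreb amide (C3–C4 acyl–vinyl bond), the radical via its N-acyloxyphthalimide.
- No ring is formed: both guaiacyl rings are bought intact; there are no protecting groups and no stereocentres.

**Step 1**
Reactants: 1 3-(4-hydroxy-3-methoxyphenyl)propanoic acid (dihydroferulic acid)
Product: 3 3-(4-hydroxy-3-methoxyphenyl)-N-methoxy-N-methylpropanamide, via acyl imidazolide 2 (not isolated)
Conditions: CDI (1.1 equiv), THF, rt, 1 h; then MeNH(OMe)·HCl (1.3 equiv), rt, 12 h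
Reagents that add atoms: N,O-dimethylhydroxylamine hydrochloride, CNOC.Cl
Why: CDI-mediated Weinreb amidation, in which the carboxylic acid reacts with CDI far faster than the phenol to give acyl imidazolide 2, which the amine then opens to the amide.

**Step 2**
Reactants: 3 3-(4-hydroxy-3-methoxyphenyl)-N-methoxy-N-methylpropanamide
Product: 5 5-(4-hydroxy-3-methoxyphenyl)pent-1-en-3-one, via bromomagnesium tetrahedral adduct 4 (not isolated)
Conditions: CH2=CHMgBr (3.0 equiv), THF, 0 °C, 2 h; inverse quench into cold 2 M HCl; used promptly
Reagents that add atoms: vinylmagnesium bromide, C=C[Mg]Br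
Why: Weinreb ketone synthesis, in which one equivalent of Grignard reagent deprotonates the phenol and a second adds to give the N,O-chelated adduct 4, which cannot collapse until the acidic inverse quench, so there is no over-addition and the released MeNHOMe is protonated before it can add to the enone.

**Step 3**
Reactants: 1 3-(4-hydroxy-3-methoxyphenyl)propanoic acid (second portion)
Product: 7 1,3-dioxoisoindolin-2-yl 3-(4-hydroxy-3-methoxyphenyl)propanoate, via O-acylisourea 6 (not isolated)
Conditions: N-hydroxyphthalimide (1.05 equiv), DIC (1.1 equiv), THF, 0 °C to rt, no DMAP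
Reagents that add atoms: N-hydroxyphthalimide, O=C1c2ccccc2C(=O)N1O
Why: Carbodiimide (Steglich-type) esterification without DMAP, in which the acidic N–OH of N-hydroxyphthalimide (pKa about 6) captures O-acylisourea 6 much faster than the neutral guaiacol OH (pKa about 10), giving the redox-active ester chemoselectively.

**Step 4**
Reactants: 5 5-(4-hydroxy-3-methoxyphenyl)pent-1-en-3-one; 7 1,3-dioxoisoindolin-2-yl 3-(4-hydroxy-3-methoxyphenyl)propanoate
Product: 10 1,7-bis(4-hydroxy-3-methoxyphenyl)heptan-3-one, via 2-arylethyl radical 8 (not isolated), via alpha-keto radical adduct 9 (not isolated)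
Conditions: Ru(bpy)3(PF6)2 (1 mol%), Hantzsch ester (1.5 equiv), i-Pr2NEt·HBF4 (1 equiv), 5 (1.5 equiv), degassed CH2Cl2 (0.1 M), blue LEDs, rt
Reagents that add atoms: none
Why: Photoredox reductive decarboxylative Giese reaction, in which Ru(I) formed by Hantzsch-ester quenching reduces the N-acyloxyphthalimide, which loses phthalimide anion and CO2 to give nucleophilic primary radical 8; this adds to the unhindered β-carbon of the vinyl ketone and adduct radical 9 is capped by H-atom transfer from the Hantzsch ester, while the mild Ru excited state does not oxidise the guaiacol rings, the base-free medium suppresses oxa-Michael addition, and no stereocentre is formed.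

**Compound list**
1 | 3-(4-hydroxy-3-methoxyphenyl)propanoic acid (dihydroferulic acid) | COc1cc(CCC(=O)O)ccc1O | starting material
2 | 3-(4-hydroxy-3-methoxyphenyl)-1-(imidazol-1-yl)propan-1-one (acyl imidazolide) | COc1cc(CCC(=O)n2ccnc2)ccc1O | intermediate
3 | 3-(4-hydroxy-3-methoxyphenyl)-N-methoxy-N-methylpropanamide | COc1cc(CCC(=O)N(C)OC)ccc1O | intermediate
4 | bis(bromomagnesium) salt of the tetrahedral adduct 5-(4-hydroxy-3-methoxyphenyl)-3-[methoxy(methyl)amino]pent-1-en-3-ol | COc1cc(CCC(C=C)(O[Mg]Br)N(C)OC)ccc1O[Mg]Br | intermediate
5 | 5-(4-hydroxy-3-methoxyphenyl)pent-1-en-3-one | C=CC(=O)CCc1ccc(O)c(OC)c1 | intermediate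
6 | O-[3-(4-hydroxy-3-methoxyphenyl)propanoyl]-N,N'-diisopropylisourea | COc1cc(CCC(=O)OC(=NC(C)C)NC(C)C)ccc1O | intermediate
7 | 1,3-dioxoisoindolin-2-yl 3-(4-hydroxy-3-methoxyphenyl)propanoate | COc1cc(CCC(=O)ON2C(=O)c3ccccc3C2=O)ccc1O | intermediate
8 | 2-(4-hydroxy-3-methoxyphenyl)ethyl radical | [CH2]Cc1ccc(O)c(OC)c1 | intermediate
9 | 1,7-bis(4-hydroxy-3-methoxyphenyl)-3-oxoheptan-4-yl radical | COc1cc(CCC[CH]C(=O)CCc2ccc(O)c(OC)c2)ccc1O | intermediate
10 | 1,7-bis(4-hydroxy-3-methoxyphenyl)heptan-3-one (achiral) | COc1cc(CCCCC(=O)CCc2ccc(O)c(OC)c2)ccc1O | target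

**Total step count:** 4 (convergent; both branches start from 1).
**Longest linear sequence:** 3 steps (1 → 3 → 5 → 10); the second branch, 1 → 7, is one step.

**Three steps most likely to fail, with fallbacks**

1. Step 4, the key radical coupling. The primary radical may simply be reduced to 4-ethylguaiacol, the vinyl ketone may telomerise, or the free phenols may interfere as H-atom donors. The fallback makes a different bond (C7–aryl) by Heck chemistry; it sets out from 3 and comes back at 10. Weinreb amide 3 is treated with but-3-enylmagnesium bromide (3 equiv, THF, 0 °C, acidic quench) to give 1-(4-hydroxy-3-methoxyphenyl)hept-6-en-3-one F1. Jeffery-type Mizoroki–Heck arylation of its terminal alkene with commercial 4-iodo-2-methoxyphenol (Pd(OAc)2, n-Bu4NCl, NaHCO3, DMF, 70 °C) gives (E)-1,7-bis(4-hydroxy-3-methoxyphenyl)hept-6-en-3-one F2 together with its 5-ene isomer. Hydrogenation (H2, 1 atm, Pd/C, EtOAc, rt) converges all linear alkene isomers on 10; only a minor branched arylation product has to be removed.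

2. Step 2, making and handling the vinyl ketone. Risks are aza-Michael addition of released MeNHOMe, polymerisation of 5, and sluggish addition to the magnesium phenoxide. The fallback reaches 5 by a neutral acyl cross-coupling instead of an organomagnesium addition; it sets out from 1 and comes back at 5. Steglich thioesterification of 1 with thiophenol (DCC, cat. DMAP, CH2Cl2, 0 °C) gives S-phenyl 3-(4-hydroxy-3-methoxyphenyl)propanethioate F3. Palladium-catalysed, copper(I)-mediated thioester–stannane coupling with tributyl(vinyl)stannane (Pd2(dba)3, tri(2-furyl)phosphine, copper(I) diphenylphosphinate, THF, rt) then delivers 5 with no amine nucleophile or basic Grignard reagent present.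

3. Step 3, chemoselective formation of the redox-active ester. Risks are acylation of the free phenol, oligoester formation, and loss of the active ester on silica. The fallback replaces the redox-active ester by an alkyl iodide radical precursor from a different commercial building block; it sets out from 5, bypasses 7 and comes back at 10. Commercial 4-(2-hydroxyethyl)-2-methoxyphenol F4 (homovanillyl alcohol) is converted by an Appel reaction (PPh3, I2, imidazole, CH2Cl2, 0 °C), selective for the aliphatic alcohol, into 4-(2-iodoethyl)-2-methoxyphenol F5. Its primary radical, generated with Zn dust and CuI in aqueous EtOH under sonication (Luche-type conjugate addition), adds to 5 to give 10.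

**Further compounds**
F1 | step 4 | 1-(4-hydroxy-3-methoxyphenyl)hept-6-en-3-one | C=CCCC(=O)CCc1ccc(O)c(OC)c1
F2 | step 4 | (E)-1,7-bis(4-hydroxy-3-methoxyphenyl)hept-6-en-3-one | COc1cc(/C=C/CCC(=O)CCc2ccc(O)c(OC)c2)ccc1O
F3 | step 2 | S-phenyl 3-(4-hydroxy-3-methoxyphenyl)propanethioate | COc1cc(CCC(=O)Sc2ccccc2)ccc1O
F4 | step 3 | 4-(2-hydroxyethyl)-2-methoxyphenol | COc1cc(CCO)ccc1O
F5 | step 3 | 4-(2-iodoethyl)-2-methoxyphenol | COc1cc(CCI)ccc1O
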